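Each reaction on the list leaves c_E − c_J − c_D unchanged: J <-> D swaps J for D, while E + D -> Z and J + E -> L each take one E together with one J or D. So the surplus, c_E minus c_J and c_D, keeps its charged value, which in the north flask is 0.910 M.

| setting | north | south-east | flask |
|---|---|---|---|
| J | 0.91 M | 0.91 M | 0.91 M |
| E | 1.82 M | 1.2 M | 1.82 M |
| temperature | 110 °C | 95 °C | 110 °C |
| remark | the very flask that is asked about, followed so far | run made earlier |  |
| time |  |  | 40 h |

| north: time / h | north: Z / % | south-east: time / h | south-east: Z / % |
|---|---|---|---|
| 3.00 | 63.6 | 0.200 | 0 |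
| 8.00 | 71.3 | 0.417 | 0 |
| 15.0 | 71.9 | 0.833 | 4.9 |
| 25.0 | 71.8 | 1.33 | 9.4 |
| 30.0 | 72.8 | 3.00 | 24.3 |

(each reading ± 1 percentage point)

- Sunday's: at 40 h raise the temperature by 20 K, then wait 3.0 d
- Tuesday's: change nothing and wait 3.0 d more
- Friday's: at 40 h take out 90 % of the Z then present, then wait 3.0 d

- what is taken out of Z is counted as made
- reactions considered so far: J <-> D; E + D -> Z; J + E -> L

- Z, in percent of the J first charged, at 40 h
- the option that brings most further Z ("none" if no option brings more than 2 percentage points) (Sunday's / Tuesday's / Friday's / none)
- Z present, with what was taken out counted in, in percent of the J first charged, after Tuesday's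
- Z present, with what was taken out counted in, in percent of the J first charged, after Friday's

At the bench I count one E for each J and read a flat curve in a flask with E to spare as J finished. The north readings from 8.00 h to 30.0 h are flat within their scatter of 1 percentage point, with a mean of 72.0 %.

The border of this rule is the ratio of c_E to c_J as charged, which stands at 2.00 in the north flask. Below one the surplus is negative, so c_E can reach zero with J or D still standing, and a flat curve then need not mean that J is gone. In the north flask c_E stays at 0.910 M or above, 50.0 % of its charge, since E is charged in excess of J. So in the north flask E + D -> Z and J + E -> L keep running while J or D stands, and I read the flat readings as c_J + c_D having come close to zero, as near as the scatter shows. J is the limiting reagent there. The rest of the charged J, 28.0 %, I then read as L. On that reading I reckon 72.0 % at 40 h and after each option, with no gain above 2 points.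

The forecast gives 72 % at 40 h, between 71.2 % and 73 %, best none, and 72.2 % after Tuesday's and 72.2 % after Friday's: “The plateau therefore most likely means J and D are used up”.

The north flask gives 71.6 % at 40 h, best none, with 71.6 % after Tuesday's and 71.6 % after Friday's.

    J ⇌ D (K = 0.790, k = 7.18 × 10⁻⁴ s⁻¹, Ea = 118 kJ mol⁻¹, ΔH = −30.0 kJ mol⁻¹)
    E + D → Z (k = 3.08 × 10⁻⁴ M⁻¹ s⁻¹, Ea = 101 kJ mol⁻¹)
    J + E → L (k = 6.34 × 10⁻⁵ M⁻¹ s⁻¹, Ea = 79.0 kJ mol⁻¹)
    (constants at 110 °C)

At 40.0 h the north flask holds 0 % of its J and 50.0 % of its E, and 0.910 M over the charge of 1.82 M is 50.0 %. A neighbour flask charged with 0.46 M of E has a surplus of −0.450 M, so c_J + c_D should stand at 0.450 M once E has run out, which is 49.5 % of the charged J. At 40.0 h that neighbour holds 0 % of its E and, in percent of the charged J, J 27.6 %, D 21.8 %, and Z 38.5 %.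

The earlier runs and the new flask are simulated from invented constants.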